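**Retrosynthetic overview**
1. Target 19 ← C1 desilylation of 18 ← one-pot double bromo-cyclisation of the acyclic (6S,7S)-trienynol 14 (all four C–O/C–Br ring bonds made in one flask).
2. Ring order in that flask: sacrificial 3-bromotetrahydrofuran (O7→C10) → bicyclic oxonium ion → oxocane/oxocene (C7–O–C13, C12–Br) → tetrahydrofuran (C6–O–C9, C10–Br) by transannular closure.
3. 14 ← Z-selective semihydrogenation ← copper-mediated coupling of alkyne 11 with (E)-1-bromopent-2-ene ← organocatalytic propargylation of aldehyde 9 (sets C7).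
4. 9 ← ester reduction and E-selective enyne olefination ← organocatalytic acetaldehyde/ethyl glyoxylate aldol (sets C6, the first stereocenter).

Assumption: acetogenin numbering is used (C1 = terminal alkyne carbon); 1 is taken as a catalogue item; the catalyst antipodes named are those expected by analogy and the mirror-image catalyst is used if the sense of induction proves opposite.

**Step 1**
Reactants: 1 3-bromo-1-(triisopropylsilyl)prop-1-yne; 2 triethyl phosphite
Product: 3 diethyl [3-(triisopropylsilyl)prop-2-yn-1-yl]phosphonate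
Conditions: neat, 120 °C, distil off EtBr
Reagents that add atoms: none
Why: Michaelis–Arbuzov reaction of a primary propargylic bromide; no stereocenter is involved.

**Step 2**
Reactants: 4 ethyl glyoxylate (commercial polymeric toluene solution); 5 acetaldehyde
Product: 7 ethyl (2S)-2-[(tert-butyldimethylsilyl)oxy]-4-oxobutanoate, via ethyl (2S)-2-hydroxy-4-oxobutanoate 6 (not isolated)
Conditions: (R)-α,α-bis[3,5-bis(trifluoromethyl)phenyl]-2-pyrrolidinemethanol (10 mol %), DMF, 4 °C; evaporate excess MeCHO; then imidazole, TBSCl, 0 °C → rt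
Reagents that add atoms: tert-butyldimethylsilyl chloride, CC(C)(C)[Si](C)(C)Cl
Why: Enamine-mediated direct cross-aldol of acetaldehyde with the activated glyoxylate, in which the catalyst hydroxyl directs attack to one glyoxylate face and sets C6 (S), followed by silylation in the same DMF solution to trap the labile β-hydroxy aldehyde.

**Step 3**
Reactants: 7 ethyl (2S)-2-[(tert-butyldimethylsilyl)oxy]-4-oxobutanoate; 3 diethyl [3-(triisopropylsilyl)prop-2-yn-1-yl]phosphonate
Product: 8 ethyl (2S,4E)-2-[(tert-butyldimethylsilyl)oxy]-7-(triisopropylsilyl)hept-4-en-6-ynoate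
Conditions: 3, LiN(SiMe3)2, THF, −78 °C; then 7, −78 → 0 °C
Reagents that add atoms: none
Why: Horner–Wadsworth–Emmons olefination with a propargylic phosphonate gives the E-enyne (about 10:1), and adding the aldehyde to the preformed anion at −78 °C avoids β-elimination so C6 is untouched.

**Step 4**
Reactants: 8 ethyl (2S,4E)-2-[(tert-butyldimethylsilyl)oxy]-7-(triisopropylsilyl)hept-4-en-6-ynoate
Product: 9 (2S,4E)-2-[(tert-butyldimethylsilyl)oxy]-7-(triisopropylsilyl)hept-4-en-6-ynal
Conditions: i-Bu2AlH (1.1 equiv), CH2Cl2, −78 °C; aq. potassium sodium tartrate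
Reagents that add atoms: none
Why: Partial reduction of an α-silyloxy ester through the stable tetrahedral aluminate at −78 °C, which keeps the C6 configuration; the aldehyde is used at once.

**Step 5**
Reactants: 9 (2S,4E)-2-[(tert-butyldimethylsilyl)oxy]-7-(triisopropylsilyl)hept-4-en-6-ynal; 10 allenylboronic acid pinacol ester
Product: 11 (3E,6S,7S)-6-[(tert-butyldimethylsilyl)oxy]-1-(triisopropylsilyl)dec-3-ene-1,9-diyn-7-ol
Conditions: (S)-3,3'-bis(2,4,6-triisopropylphenyl)-1,1'-binaphthyl-2,2'-diyl hydrogen phosphate ((S)-TRIP, 10 mol %), 4 Å MS, toluene, −30 °C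
Reagents that add atoms: none
Why: Chiral phosphoric acid-catalysed propargylboration through a closed six-membered SE2' transition state, where catalyst control sets C7 (S) syn to the C6 silyl ether against the modest Felkin preference of the aldehyde.

**Step 6**
Reactants: 11 (3E,6S,7S)-6-[(tert-butyldimethylsilyl)oxy]-1-(triisopropylsilyl)dec-3-ene-1,9-diyn-7-ol; 12 (E)-1-bromopent-2-ene
Product: 13 (3E,6S,7S,12E)-6-[(tert-butyldimethylsilyl)oxy]-1-(triisopropylsilyl)pentadeca-3,12-diene-1,9-diyn-7-ol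
Conditions: CuI (20 mol %), NaI, K2CO3, DMF, rt
Reagents that add atoms: none
Why: Copper-acetylide SN2 alkylation of the only terminal alkyne with a primary allylic bromide gives the skipped enyne with the E-alkene retained and the free hydroxyl tolerated.

**Step 7**
Reactants: 13 (3E,6S,7S,12E)-6-[(tert-butyldimethylsilyl)oxy]-1-(triisopropylsilyl)pentadeca-3,12-diene-1,9-diyn-7-ol
Product: 14 (3E,6S,7S,9Z,12E)-6-[(tert-butyldimethylsilyl)oxy]-1-(triisopropylsilyl)pentadeca-3,9,12-trien-1-yn-7-ol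
Conditions: H2 (1 atm), Pd/CaCO3 poisoned with Pb(OAc)2, quinoline, EtOAc, rt, stop at 1 equiv H2
Reagents that add atoms: none
Why: Lindlar semihydrogenation adds H2 syn to the dialkyl alkyne to give the 9Z-alkene, while the bulky triisopropylsilyl-capped alkyne is much slower.

**Step 8**
Reactants: 14 (3E,6S,7S,9Z,12E)-6-[(tert-butyldimethylsilyl)oxy]-1-(triisopropylsilyl)pentadeca-3,9,12-trien-1-yn-7-ol
Product: 18 (3E,6S,7S,9S,10S,12S,13R)-10,12-dibromo-6,9:7,13-diepoxy-1-(triisopropylsilyl)pentadec-3-en-1-yne, via all-cis bromotetrahydrofuran 15 (not isolated), via bicyclic oxonium ion 16 (not isolated), via trans-oxocene 17 (not isolated)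
Conditions: N-bromosuccinimide (2.3 equiv), (CF3)2CHOH/CH2Cl2 1:4, 4 Å MS, −40 → 0 °C
Reagents that add atoms: N-bromosuccinimide, O=C1CCC(=O)N1Br
Why: Proposed new method: a bromonium-relay ring expansion in which (a) Br+ on the 9Z-alkene is trapped 5-endo by the free C7–OH (the bulky silyl ether at O6 does not compete) to give the 2,5-cis bromotetrahydrofuran 15, as Z-homoallylic alcohols do in 5-endo halocyclisations; (b) Br+ on the 12E-alkene is trapped 5-endo by the ring oxygen to give the cis-fused oxonium ion 16, where anti addition to the E-alkene with ethyl on the convex face fixes 12S,13R and the α,α'-trans relation to C7; (c) the C9 bromide, anti to the C10–O+ bond, pushes that bond out and the Br+ is passed on to another alkene, which unveils the 9Z-alkene inside the eight-membered ring (17) and makes the first Br+ a recycled template; (d) a second Br+ on the alkene face anti to the C6 side chain is captured transannularly (5-exo) by the O6 silyl ether with loss of the silyl group, which forces 9S,10S because O6 can only reach C9 from the C7 face and Br must be anti; every ring-forming event has a five-membered transition state, and the closest known reactions are the bromonium-induced ring expansion of tetrahydrofurans to oxocanes through bicyclic oxonium ions, 5-endo halocyclisation of homoallylic alcohols, alkene-to-alkene Br+ transfer and the biomimetic transannular bromoetherification of laurencin-type oxocenes.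

**Step 9**
Reactants: 18 (3E,6S,7S,9S,10S,12S,13R)-10,12-dibromo-6,9:7,13-diepoxy-1-(triisopropylsilyl)pentadec-3-en-1-yne
Product: 19 (3E,6S,7S,9S,10S,12S,13R)-10,12-dibromo-6,9:7,13-diepoxypentadec-3-en-1-yne
Conditions: Bu4NF (1.2 equiv), THF, −20 → 0 °C, 20 min; aq. NH4Cl
Reagents that add atoms: none
Why: Fluoride-induced protodesilylation of the alkynylsilane at low temperature, short enough to spare the two secondary bromides; no stereocenter is touched.

**Compound list**
1 | 3-bromo-1-(triisopropylsilyl)prop-1-yne | BrCC#C[Si](C(C)C)(C(C)C)C(C)C | starting material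
2 | triethyl phosphite | CCOP(OCC)OCC | starting material
3 | diethyl [3-(triisopropylsilyl)prop-2-yn-1-yl]phosphonate | CCOP(=O)(CC#C[Si](C(C)C)(C(C)C)C(C)C)OCC | intermediate
4 | ethyl glyoxylate | CCOC(=O)C=O | starting material
5 | acetaldehyde | CC=O | starting material
6 | ethyl (2S)-2-hydroxy-4-oxobutanoate | CCOC(=O)[C@H](CC=O)O | intermediate
7 | ethyl (2S)-2-[(tert-butyldimethylsilyl)oxy]-4-oxobutanoate | CCOC(=O)[C@H](CC=O)O[Si](C)(C)C(C)(C)C | intermediate
8 | ethyl (2S,4E)-2-[(tert-butyldimethylsilyl)oxy]-7-(triisopropylsilyl)hept-4-en-6-ynoate | CCOC(=O)[C@H](C/C=C/C#C[Si](C(C)C)(C(C)C)C(C)C)O[Si](C)(C)C(C)(C)C | intermediate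
9 | (2S,4E)-2-[(tert-butyldimethylsilyl)oxy]-7-(triisopropylsilyl)hept-4-en-6-ynal | O=C[C@H](C/C=C/C#C[Si](C(C)C)(C(C)C)C(C)C)O[Si](C)(C)C(C)(C)C | intermediate
10 | allenylboronic acid pinacol ester (4,4,5,5-tetramethyl-2-(propa-1,2-dien-1-yl)-1,3,2-dioxaborolane) | C=C=CB1OC(C)(C)C(C)(C)O1 | starting material
11 | (3E,6S,7S)-6-[(tert-butyldimethylsilyl)oxy]-1-(triisopropylsilyl)dec-3-ene-1,9-diyn-7-ol | C#CC[C@H](O)[C@H](C/C=C/C#C[Si](C(C)C)(C(C)C)C(C)C)O[Si](C)(C)C(C)(C)C | intermediate
12 | (E)-1-bromopent-2-ene | CC/C=C/CBr | starting material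
13 | (3E,6S,7S,12E)-6-[(tert-butyldimethylsilyl)oxy]-1-(triisopropylsilyl)pentadeca-3,12-diene-1,9-diyn-7-ol | CC/C=C/CC#CC[C@H](O)[C@H](C/C=C/C#C[Si](C(C)C)(C(C)C)C(C)C)O[Si](C)(C)C(C)(C)C | intermediate
14 | (3E,6S,7S,9Z,12E)-6-[(tert-butyldimethylsilyl)oxy]-1-(triisopropylsilyl)pentadeca-3,9,12-trien-1-yn-7-ol | CC/C=C/C/C=C\C[C@H](O)[C@H](C/C=C/C#C[Si](C(C)C)(C(C)C)C(C)C)O[Si](C)(C)C(C)(C)C | intermediate
15 | all-cis bromotetrahydrofuran: (3E,6S,7S,9S,10S,12E)-9-bromo-6-[(tert-butyldimethylsilyl)oxy]-7,10-epoxy-1-(triisopropylsilyl)pentadeca-3,12-dien-1-yne | CC/C=C/C[C@@H]1O[C@@H](C[C@@H]1Br)[C@H](C/C=C/C#C[Si](C(C)C)(C(C)C)C(C)C)O[Si](C)(C)C(C)(C)C | intermediate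
16 | bicyclic oxonium ion (1-oxoniabicyclo[3.3.0]octane, O+ bonded to C7, C10 and C13; 6S,7S,9S,10S,12S,13R; bromine at C9 and C12, ethyl at C13, silyloxy side chain at C7) | CC[C@@H]1[C@@H](Br)C[C@H]2[C@@H](Br)C[C@H]([O+]12)[C@H](C/C=C/C#C[Si](C(C)C)(C(C)C)C(C)C)O[Si](C)(C)C(C)(C)C | intermediate
17 | trans-oxocene: (3E,6S,7S,9Z,12S,13R)-12-bromo-6-[(tert-butyldimethylsilyl)oxy]-7,13-epoxy-1-(triisopropylsilyl)pentadeca-3,9-dien-1-yne | CC[C@H]1O[C@@H](C/C=C\C[C@@H]1Br)[C@H](C/C=C/C#C[Si](C(C)C)(C(C)C)C(C)C)O[Si](C)(C)C(C)(C)C | intermediate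
18 | (3E,6S,7S,9S,10S,12S,13R)-10,12-dibromo-6,9:7,13-diepoxy-1-(triisopropylsilyl)pentadec-3-en-1-yne | CC(C)[Si](C(C)C)(C(C)C)C#C/C=C/C[C@@H]1O[C@H]2C[C@@H]1O[C@H](CC)[C@@H](Br)C[C@@H]2Br | intermediate
19 | (3E,6S,7S,9S,10S,12S,13R)-10,12-dibromo-6,9:7,13-diepoxypentadec-3-en-1-yne | C#C/C=C/C[C@@H]1O[C@H]2C[C@@H]1O[C@H](CC)[C@@H](Br)C[C@@H]2Br | target

**Step count**
Total: 9 steps. Longest linear sequence: 8 steps (steps 2 to 9; step 1 is a side branch).

**Three steps most likely to fail**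

Step 8 (the proposed new cascade). The risks are 5-exo attack of the O6 silyl ether in the first event, formation of the 2,5-trans bromotetrahydrofuran (which would lead to the 12,13-diastereomer), and capture of 16 by an external nucleophile. The fallback uses known chemistry only, sets out from aldehyde 9 and comes back at oxocene 17. Aldehyde 9 is allylated with allylboronic acid pinacol ester under the (S)-TRIP catalysis of step 5 to give the homoallylic alcohol F1. Methyl 2-diazobutanoate F2 is made by deacylative diazo transfer to methyl 2-ethyl-3-oxobutanoate. O–H insertion of F2 into F1 with Rh2(O2CCPh3)4 in CH2Cl2 gives the α-alkoxy ester F3, with the C13 epimer removed by chromatography. i-Bu2AlH at −78 °C gives the aldehyde F4. Chelation-controlled allylation (allylMgBr, MgBr2·OEt2, CH2Cl2, −78 °C) gives the syn dienol F5. Ring-closing metathesis with the second-generation Grubbs catalyst (CH2Cl2, 40 °C, high dilution) gives the oxocenol F6; the silyl-capped enyne is a poor metathesis partner. CBr4 and P(n-C8H17)3 in toluene at 70 °C replace the C12 hydroxyl by bromide with inversion and give 17. 17 is then closed to 18 with N-bromosuccinimide (1.1 equiv) in CH2Cl2 at 0 °C, the known transannular bromoetherification of a laurencin-type oxocene.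

Step 5 (catalyst control against the Felkin preference of the α-silyloxy aldehyde). The fallback sets out from 9 and comes back at 11. Propargylation of 9 with 10 in the matched sense, using (R)-TRIP, gives the C7-epimeric anti alcohol F7 cleanly. Mitsunobu inversion (4-nitrobenzoic acid, PPh3, diisopropyl azodicarboxylate, toluene, 0 °C) gives the inverted 4-nitrobenzoate F8. K2CO3 in MeOH then returns 11.

Step 7 (over-reduction, or reduction of the silyl enyne, on Lindlar hydrogenation). The fallback sets out from 9, comes back at 14 and builds the 9Z-alkene by olefination instead of alkyne reduction, bypassing steps 5 to 7. A diarylprolinol-catalysed acetaldehyde aldol on 9, as in step 2 and under catalyst control, gives the β-hydroxy aldehyde F9. (E)-Hex-3-en-1-ol is converted with CBr4 and PPh3 into (E)-1-bromohex-3-ene F10. Heating F10 with PPh3 in MeCN gives [(E)-hex-3-en-1-yl]triphenylphosphonium bromide F11. The salt-free ylide from F11 (NaN(SiMe3)2, THF, −78 °C, 2.2 equiv) reacts with F9 in a Z-selective Wittig reaction to give 14.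

**Further compounds**
F1 | step 8 | (3E,6S,7S)-6-[(tert-butyldimethylsilyl)oxy]-1-(triisopropylsilyl)deca-3,9-dien-1-yn-7-ol | C=CC[C@H](O)[C@H](C/C=C/C#C[Si](C(C)C)(C(C)C)C(C)C)O[Si](C)(C)C(C)(C)C
F2 | step 8 | methyl 2-diazobutanoate | CCC(=[N+]=[N-])C(=O)OC
F3 | step 8 | methyl (2R)-2-{[(3E,6S,7S)-6-[(tert-butyldimethylsilyl)oxy]-1-(triisopropylsilyl)deca-3,9-dien-1-yn-7-yl]oxy}butanoate | CC[C@H](C(=O)OC)O[C@@H](CC=C)[C@H](C/C=C/C#C[Si](C(C)C)(C(C)C)C(C)C)O[Si](C)(C)C(C)(C)C
F4 | step 8 | (2R)-2-{[(3E,6S,7S)-6-[(tert-butyldimethylsilyl)oxy]-1-(triisopropylsilyl)deca-3,9-dien-1-yn-7-yl]oxy}butanal | CC[C@H](C=O)O[C@@H](CC=C)[C@H](C/C=C/C#C[Si](C(C)C)(C(C)C)C(C)C)O[Si](C)(C)C(C)(C)C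
F5 | step 8 | (3R,4R)-3-{[(3E,6S,7S)-6-[(tert-butyldimethylsilyl)oxy]-1-(triisopropylsilyl)deca-3,9-dien-1-yn-7-yl]oxy}hept-6-en-4-ol | CC[C@H]([C@H](O)CC=C)O[C@@H](CC=C)[C@H](C/C=C/C#C[Si](C(C)C)(C(C)C)C(C)C)O[Si](C)(C)C(C)(C)C
F6 | step 8 | (3E,6S,7S,9Z,12R,13R)-6-[(tert-butyldimethylsilyl)oxy]-7,13-epoxy-1-(triisopropylsilyl)pentadeca-3,9-dien-1-yn-12-ol | CC[C@H]1O[C@@H](C/C=C\C[C@H]1O)[C@H](C/C=C/C#C[Si](C(C)C)(C(C)C)C(C)C)O[Si](C)(C)C(C)(C)C
F7 | step 5 | (3E,6S,7R)-6-[(tert-butyldimethylsilyl)oxy]-1-(triisopropylsilyl)dec-3-ene-1,9-diyn-7-ol | C#CC[C@@H](O)[C@H](C/C=C/C#C[Si](C(C)C)(C(C)C)C(C)C)O[Si](C)(C)C(C)(C)C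
F8 | step 5 | (3E,6S,7S)-6-[(tert-butyldimethylsilyl)oxy]-1-(triisopropylsilyl)dec-3-ene-1,9-diyn-7-yl 4-nitrobenzoate | C#CC[C@H](OC(=O)c1ccc(cc1)[N+](=O)[O-])[C@H](C/C=C/C#C[Si](C(C)C)(C(C)C)C(C)C)O[Si](C)(C)C(C)(C)C
F9 | step 7 | (3S,4S,6E)-4-[(tert-butyldimethylsilyl)oxy]-3-hydroxy-9-(triisopropylsilyl)non-6-en-8-ynal | O=CC[C@H](O)[C@H](C/C=C/C#C[Si](C(C)C)(C(C)C)C(C)C)O[Si](C)(C)C(C)(C)C
F10 | step 7 | (E)-1-bromohex-3-ene | CC/C=C/CCBr
F11 | step 7 | [(E)-hex-3-en-1-yl]triphenylphosphonium bromide | CC/C=C/CC[P+](c1ccccc1)(c1ccccc1)c1ccccc1.[Br-]
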